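**Retrosynthetic overview**

1. Target 18 ← 17 (benzoate cleavage) ← 16 (ketone C=O to C=CH2) ← methyl ketone 13 + 3-methylbut-2-enal 14 (aldol bond; carbinol set by a chiral boron enolate).
2. 13 ← cyclohexene 12 by Markovnikov addition of H/Br across the ring alkene (Br to the methyl-bearing carbon, anti to the neighbouring C–Cl).
3. The only ring is made once, in step 6: Diels–Alder disconnection of the ring bonds C1–C6 and C2–C3 (target numbering: C1 carbinol, C3 CHCl, C4 CMeBr) into (E)-1-chloro-2-methylbuta-1,3-diene 5 and 2-(benzoyloxy)prop-2-enal 9.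
4. Enabling feature: ring C1 is a quaternary carbinol carbon carrying O and an sp2 side-chain carbon, with a CH2 neighbour (C2), which is an α-oxyacrolein; C3(Cl)–C4(CH3)–C5–C6 is a 1-chloro-2-methylbutadiene, and the C4=C5 alkene left by the cycloaddition sits exactly where H and Br are still missing.
5. Stereocontrol: C1 by the chiral ammonium catalyst and C3 by the endo rule (same step), C4 from C3, side-chain carbinol by reagent control.

Key step: step 6

Remark on the chemistry: the antipodes of the diamine salt (step 6) and of Ipc2BCl (step 10) named below are assumed to be the ones that open the Si face of C2 of the acrolein and the Si face of the enal carbonyl; if a model reaction shows the opposite sense, the mirror-image reagent is used with no other change.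

**Step 1**
Reactants: 1 prop-2-yn-1-ol
Product: 3 (E)-3-chloro-2-methylprop-2-en-1-ol, via alkenylalane 2 (not isolated)
Conditions: AlMe3 (3 equiv), Cp2ZrCl2 (0.25 equiv), CH2Cl2, 0 °C → rt; then N-chlorosuccinimide, THF, −30 → 0 °C; aq. HCl
Reagents that add atoms: trimethylaluminium C[Al](C)C; N-chlorosuccinimide O=C1CCC(=O)N1Cl
Why: Zirconium-catalysed syn-carboalumination of the alkyne (Negishi carboalumination) puts CH3 on the internal carbon and Al on the terminus, and chlorodealumination with retention fixes the (E)-geometry (Cl trans to CH2OH); no stereocenter is formed.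

**Step 2**
Reactants: 3 (E)-3-chloro-2-methylprop-2-en-1-ol
Product: 4 (E)-3-chloro-2-methylprop-2-enal
Conditions: MnO2 (10 equiv), CH2Cl2, rt
Reagents that add atoms: none
Why: Allylic alcohol oxidation with activated MnO2 is neutral and selective, so the vinyl chloride and the alkene geometry should be untouched.

**Step 3**
Reactants: 4 (E)-3-chloro-2-methylprop-2-enal
Product: 5 (E)-1-chloro-2-methylbuta-1,3-diene
Conditions: Ph3PCH3Br, NaN(SiMe3)2, triglyme, 0 °C → rt; diene distilled from the mixture
Reagents that add atoms: methyltriphenylphosphonium bromide C[P+](c1ccccc1)(c1ccccc1)c1ccccc1.[Br-]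
Why: Wittig methylenation by fast 1,2-addition of the non-stabilised ylide to the aldehyde should give the volatile diene without touching the trisubstituted C=C, so Cl stays trans to the new vinyl group.

**Step 4**
Reactants: 6 2,2-dimethyl-1,3-dioxan-5-one
Product: 8 2,2-dimethyl-4H-1,3-dioxin-5-yl benzoate, via potassium enolate 7 (not isolated)
Conditions: KN(SiMe3)2, THF, −78 °C; then BzCl, −78 → 0 °C
Reagents that add atoms: benzoyl chloride O=C(Cl)c1ccccc1
Why: Enolate O-acylation: the dissociated potassium enolate should be acylated on oxygen by the hard acyl chloride to give the enol ester; no stereocenter is formed.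

**Step 5**
Reactants: 8 2,2-dimethyl-4H-1,3-dioxin-5-yl benzoate
Product: 9 2-(benzoyloxy)prop-2-enal
Conditions: toluene, 110 °C, BHT (trace)
Reagents that add atoms: none
Why: Thermal retro-hetero-Diels–Alder reaction of the 4H-1,3-dioxin should expel acetone and unveil the α-acyloxy enal under neutral conditions.

**Step 6**
Reactants: 5 (E)-1-chloro-2-methylbuta-1,3-diene; 9 2-(benzoyloxy)prop-2-enal
Product: 10 (1R,5S)-5-chloro-1-formyl-4-methylcyclohex-3-en-1-yl benzoate
Conditions: (S)-1,1'-binaphthyl-2,2'-diamine (10 mol %), HNTf2 (19 mol %), 5 (3 equiv), EtCN, −40 → −20 °C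
Reagents that add atoms: none
Why: The primary ammonium salt condenses reversibly with the aldehyde of 9 to an aldiminium ion whose lowered LUMO undergoes a concerted but asynchronous [4+2] cycloaddition with 5, and hydrolysis releases 10 and the catalyst; the closest known reaction type is the chiral primary-ammonium-catalysed enantioselective Diels–Alder reaction of α-(acyloxy)acroleins with simple dienes. The six-membered ring is closed by an intermolecular suprafacial [4π+2π] addition that forms C1–C2 and C5–C6 of 10 in one operation. C1 is set by the catalyst, whose binaphthyl unit should leave the Si face of the acrolein C2 open to the diene, and C5 is set relative to C1 by the endo orientation of the iminium carbon towards the (E)-diene, which places Cl cis to the formyl group. The step needs regioselectivity (the chlorine-bearing diene terminus must bond to the CH2 of the dienophile); this is secured by the 2-methyl group, which makes the developing allyl cation tertiary (para orientation), and by sterics, because the fully substituted dienophile carbon then meets the unsubstituted diene terminus, chlorine being only a weak opposing director. It also needs endo and facial selectivity, which the geometrically pure (E)-diene (only this isomer can reach the s-cis form) and the twofold-symmetric diammonium catalyst should provide.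

**Step 7**
Reactants: 10 (1R,5S)-5-chloro-1-formyl-4-methylcyclohex-3-en-1-yl benzoate
Product: 11 (1R,5S)-5-chloro-1-(1-hydroxyethyl)-4-methylcyclohex-3-en-1-yl benzoate (both carbinol epimers)
Conditions: MeTi(OiPr)3 (1.5 equiv), THF, −40 → 0 °C; aq. NH4Cl
Reagents that add atoms: methyltitanium triisopropoxide C[Ti](OC(C)C)(OC(C)C)OC(C)C
Why: Chemoselective carbonyl addition of the non-basic methyltitanium reagent to the aldehyde should leave the benzoate and the allylic chloride alone and avoid acyl migration; the new carbinol centre forms as a mixture, which does not matter because it is oxidised in step 8.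

**Step 8**
Reactants: 11 (1R,5S)-5-chloro-1-(1-hydroxyethyl)-4-methylcyclohex-3-en-1-yl benzoate
Product: 12 (1R,5S)-1-acetyl-5-chloro-4-methylcyclohex-3-en-1-yl benzoate
Conditions: Dess–Martin periodinane, NaHCO3, CH2Cl2, 0 °C → rt
Reagents that add atoms: none
Why: Dess–Martin oxidation under buffered neutral conditions should give the methyl ketone without ionising the allylic chloride or moving the γ,δ-alkene.

**Step 9**
Reactants: 12 (1R,5S)-1-acetyl-5-chloro-4-methylcyclohex-3-en-1-yl benzoate
Product: 13 (1R,3S,4S)-1-acetyl-4-bromo-3-chloro-4-methylcyclohexyl benzoate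
Conditions: Co(acac)2 (0.3 equiv), t-BuOOH (0.3 equiv), Et3SiH (4 equiv), TsBr (2.5 equiv), n-PrOH, rt
Reagents that add atoms: p-toluenesulfonyl bromide Cc1ccc(cc1)S(=O)(=O)Br
Why: Markovnikov hydrobromination by metal-hydride hydrogen atom transfer (Mukaiyama type): the cobalt hydride gives H• to the unsubstituted alkene carbon and the tertiary radical takes Br from TsBr; the new C–Br centre is set by the adjacent C–Cl bond, which should align with the half-filled orbital (also avoiding eclipsing with the methyl group) so that bromine arrives axially on the face anti to chlorine.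

**Step 10**
Reactants: 13 (1R,3S,4S)-1-acetyl-4-bromo-3-chloro-4-methylcyclohexyl benzoate; 14 3-methylbut-2-enal
Product: 16 (1R,3S,4S)-4-bromo-3-chloro-1-[(3S)-3-hydroxy-5-methylhex-4-enoyl]-4-methylcyclohexyl benzoate, via boron enolate 15 (not isolated)
Conditions: (+)-Ipc2BCl (1.5 equiv), Et3N (2 equiv), Et2O, −78 → 0 °C; then 14, −78 → −20 °C; then H2O2, MeOH, pH 7 buffer, 0 °C
Reagents that add atoms: none
Why: Boron-mediated aldol addition: soft enolisation on the only enolisable side (the methyl group) avoids the basicity that would cause acyl transfer of the α-benzoate or elimination of the halides, and the diisopinocampheylboron enolate should add through a cyclic six-membered transition state to the Si face of the enal, reagent control setting the (S)-carbinol.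

**Step 11**
Reactants: 16 (1R,3S,4S)-4-bromo-3-chloro-1-[(3S)-3-hydroxy-5-methylhex-4-enoyl]-4-methylcyclohexyl benzoate
Product: 17 (1R,3S,4S)-4-bromo-3-chloro-1-[(4S)-4-hydroxy-6-methylhepta-1,5-dien-2-yl]-4-methylcyclohexyl benzoate
Conditions: Cp2Ti(μ-Cl)(μ-CH2)AlMe2 (3 equiv), pyridine, THF/toluene, −40 → 0 °C; aq. NaOH
Reagents that add atoms: Tebbe reagent Cp2Ti(μ-Cl)(μ-CH2)AlMe2 C[Al-]1(C)C[Ti]([Cl+]1)(C2C=CC=C2)C3C=CC=C3
Why: Tebbe methylenation: the titanium methylidene is non-basic, so the β-hydroxy ketone should not undergo retro-aldol cleavage (the free hydroxyl only consumes one equivalent as a titanium alkoxide), and it should attack the ketone faster than the hindered tertiary benzoate; no stereocenter is formed or touched.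

**Step 12**
Reactants: 17 (1R,3S,4S)-4-bromo-3-chloro-1-[(4S)-4-hydroxy-6-methylhepta-1,5-dien-2-yl]-4-methylcyclohexyl benzoate
Product: 18 (1R,3S,4S)-4-bromo-3-chloro-1-[(4S)-4-hydroxy-6-methylhepta-1,5-dien-2-yl]-4-methylcyclohexan-1-ol
Conditions: iBu2AlH (3.5 equiv), CH2Cl2, −78 °C; aq. KNaC4H4O6
Reagents that add atoms: none
Why: Reductive ester cleavage at low temperature should free the tertiary alcohol under conditions to which the tertiary bromide, the secondary chloride and both alkenes are inert; no stereocenter is touched.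

**Compound list**

1 | prop-2-yn-1-ol | C#CCO | starting material
2 | dimethylaluminium (E)-3-(dimethylalumanyl)-2-methylprop-2-en-1-olate (alkenylalane) | C[Al](C)OC/C(C)=C/[Al](C)C | intermediate
3 | (E)-3-chloro-2-methylprop-2-en-1-ol | OC/C(C)=C/Cl | intermediate
4 | (E)-3-chloro-2-methylprop-2-enal | O=C/C(C)=C/Cl | intermediate
5 | (E)-1-chloro-2-methylbuta-1,3-diene | C=C/C(C)=C/Cl | intermediate
6 | 2,2-dimethyl-1,3-dioxan-5-one | CC1(C)OCC(=O)CO1 | starting material
7 | potassium 2,2-dimethyl-4H-1,3-dioxin-5-olate | CC1(C)OCC([O-])=CO1.[K+] | intermediate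
8 | 2,2-dimethyl-4H-1,3-dioxin-5-yl benzoate | CC1(C)OCC(OC(=O)c2ccccc2)=CO1 | intermediate
9 | 2-(benzoyloxy)prop-2-enal | C=C(OC(=O)c1ccccc1)C=O | intermediate
10 | (1R,5S)-5-chloro-1-formyl-4-methylcyclohex-3-en-1-yl benzoate | O=C[C@@]1(OC(=O)c2ccccc2)CC=C(C)[C@@H](Cl)C1 | intermediate
11 | (1R,5S)-5-chloro-1-(1-hydroxyethyl)-4-methylcyclohex-3-en-1-yl benzoate (both carbinol epimers) | CC(O)[C@@]1(OC(=O)c2ccccc2)CC=C(C)[C@@H](Cl)C1 | intermediate
12 | (1R,5S)-1-acetyl-5-chloro-4-methylcyclohex-3-en-1-yl benzoate | CC(=O)[C@@]1(OC(=O)c2ccccc2)CC=C(C)[C@@H](Cl)C1 | intermediate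
13 | (1R,3S,4S)-1-acetyl-4-bromo-3-chloro-4-methylcyclohexyl benzoate | CC(=O)[C@@]1(OC(=O)c2ccccc2)CC[C@](C)(Br)[C@@H](Cl)C1 | intermediate
14 | 3-methylbut-2-enal | CC(C)=CC=O | starting material
15 | (1R,3S,4S)-4-bromo-3-chloro-1-{1-[bis((+)-isopinocampheyl)boranyloxy]ethenyl}-4-methylcyclohexyl benzoate (boron enolate) | C=C(OB([C@H]1C[C@H]2C[C@@H]([C@@H]1C)C2(C)C)[C@H]1C[C@H]2C[C@@H]([C@@H]1C)C2(C)C)[C@@]1(OC(=O)c2ccccc2)CC[C@](C)(Br)[C@@H](Cl)C1 | intermediate
16 | (1R,3S,4S)-4-bromo-3-chloro-1-[(3S)-3-hydroxy-5-methylhex-4-enoyl]-4-methylcyclohexyl benzoate | O=C(C[C@H](O)C=C(C)C)[C@@]1(OC(=O)c2ccccc2)CC[C@](C)(Br)[C@@H](Cl)C1 | intermediate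
17 | (1R,3S,4S)-4-bromo-3-chloro-1-[(4S)-4-hydroxy-6-methylhepta-1,5-dien-2-yl]-4-methylcyclohexyl benzoate | C=C(C[C@H](O)C=C(C)C)[C@@]1(OC(=O)c2ccccc2)CC[C@](C)(Br)[C@@H](Cl)C1 | intermediate
18 | (1R,3S,4S)-4-bromo-3-chloro-1-[(4S)-4-hydroxy-6-methylhepta-1,5-dien-2-yl]-4-methylcyclohexan-1-ol | C=C(C[C@H](O)C=C(C)C)[C@@]1(O)CC[C@](C)(Br)[C@@H](Cl)C1 | target

**Step count and risks**

Total: 12 steps. Longest linear sequence: 10 steps (steps 1–3 and 6–12).

Step 6 (Diels–Alder). The chlorine-deactivated diene may add so slowly that the dienophile oligomerises, or chlorine may erode the regio- and endo-selectivity. Fallback: introduce the chloride after the ring is made. Setting out from 9, the same ammonium-catalysed Diels–Alder reaction with commercial isoprene (para orientation) should give (S)-1-formyl-4-methylcyclohex-3-en-1-yl benzoate F1. Allylic hydroxylation with SeO2 (cat.)/t-BuOOH in CH2Cl2 goes to the ring CH2 next to the methyl-bearing alkene carbon and should give, after separation from its C5 epimer, (1R,5R)-1-formyl-5-hydroxy-4-methylcyclohex-3-en-1-yl benzoate F2. PPh3/Cl3CC(O)CCl3 then converts the allylic alcohol into the chloride with inversion, and the route is rejoined at 10.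

Step 9 (hydrobromination). Bromine transfer to the tertiary radical may occur on the face syn to chlorine if the ring conformer with equatorial chlorine reacts. Fallback: relay the configuration through a temporary lactone. Setting out from 10, Pinnick oxidation (NaClO2, NaH2PO4, 2-methylbut-2-ene) gives (1R,5S)-1-(benzoyloxy)-5-chloro-4-methylcyclohex-3-ene-1-carboxylic acid F3. TfOH (cat.) in CH2Cl2 should close the carboxyl group onto the tertiary cation on its own face to give (1R,4R,6S)-6-chloro-1-methyl-3-oxo-2-oxabicyclo[2.2.2]octan-4-yl benzoate F4. HBr in AcOH/CH2Cl2 cleaves the tertiary alkyl–oxygen bond with bromide entering anti to the departing carboxylate, giving (1R,3S,4S)-1-(benzoyloxy)-4-bromo-3-chloro-4-methylcyclohexane-1-carboxylic acid F5. (COCl)2/cat. DMF gives (1R,3S,4S)-4-bromo-3-chloro-1-(chlorocarbonyl)-4-methylcyclohexyl benzoate F6, and Me2CuLi at −78 °C gives the methyl ketone, rejoining the route at 13.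

Step 10 (aldol). Facial discrimination of the enal by the chiral boron enolate may be diluted by the hindered quaternary α-centre, giving a mixture of carbinol epimers. Fallback: set the carbinol by reduction instead of by C–C bond formation. Setting out from 13, aldol addition with achiral (c-C6H11)2BCl/Et3N and 14 gives (1R,3S,4S)-4-bromo-3-chloro-1-(3-hydroxy-5-methylhex-4-enoyl)-4-methylcyclohexyl benzoate (both carbinol epimers) F7. Methylenation as in step 11 gives (1R,3S,4S)-4-bromo-3-chloro-1-(4-hydroxy-6-methylhepta-1,5-dien-2-yl)-4-methylcyclohexyl benzoate (both carbinol epimers) F8. Dess–Martin oxidation gives (1R,3S,4S)-4-bromo-3-chloro-4-methyl-1-(6-methyl-4-oxohepta-1,5-dien-2-yl)cyclohexyl benzoate F9. Corey–Bakshi–Shibata reduction with the (R)-methyl-oxazaborolidine and catecholborane at −78 °C should then deliver the (S)-carbinol, rejoining the route at 17.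

**Further compounds**

F1 | step 6 | (S)-1-formyl-4-methylcyclohex-3-en-1-yl benzoate | O=C[C@@]1(OC(=O)c2ccccc2)CC=C(C)CC1
F2 | step 6 | (1R,5R)-1-formyl-5-hydroxy-4-methylcyclohex-3-en-1-yl benzoate | O=C[C@@]1(OC(=O)c2ccccc2)CC=C(C)[C@H](O)C1
F3 | step 9 | (1R,5S)-1-(benzoyloxy)-5-chloro-4-methylcyclohex-3-ene-1-carboxylic acid | OC(=O)[C@@]1(OC(=O)c2ccccc2)CC=C(C)[C@@H](Cl)C1
F4 | step 9 | (1R,4R,6S)-6-chloro-1-methyl-3-oxo-2-oxabicyclo[2.2.2]octan-4-yl benzoate | O=C1O[C@]2(C)CC[C@@]1(OC(=O)c3ccccc3)C[C@@H]2Cl
F5 | step 9 | (1R,3S,4S)-1-(benzoyloxy)-4-bromo-3-chloro-4-methylcyclohexane-1-carboxylic acid | OC(=O)[C@@]1(OC(=O)c2ccccc2)CC[C@](C)(Br)[C@@H](Cl)C1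
F6 | step 9 | (1R,3S,4S)-4-bromo-3-chloro-1-(chlorocarbonyl)-4-methylcyclohexyl benzoate | ClC(=O)[C@@]1(OC(=O)c2ccccc2)CC[C@](C)(Br)[C@@H](Cl)C1
F7 | step 10 | (1R,3S,4S)-4-bromo-3-chloro-1-(3-hydroxy-5-methylhex-4-enoyl)-4-methylcyclohexyl benzoate (both carbinol epimers) | O=C(CC(O)C=C(C)C)[C@@]1(OC(=O)c2ccccc2)CC[C@](C)(Br)[C@@H](Cl)C1
F8 | step 10 | (1R,3S,4S)-4-bromo-3-chloro-1-(4-hydroxy-6-methylhepta-1,5-dien-2-yl)-4-methylcyclohexyl benzoate (both carbinol epimers) | C=C(CC(O)C=C(C)C)[C@@]1(OC(=O)c2ccccc2)CC[C@](C)(Br)[C@@H](Cl)C1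
F9 | step 10 | (1R,3S,4S)-4-bromo-3-chloro-4-methyl-1-(6-methyl-4-oxohepta-1,5-dien-2-yl)cyclohexyl benzoate | C=C(CC(=O)C=C(C)C)[C@@]1(OC(=O)c2ccccc2)CC[C@](C)(Br)[C@@H](Cl)C1
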